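Everything rests on disconnecting ring F, the middle phenol of the C6 side chain. Its C–OH carbon is flanked by two ortho carbons that each carry a CH2 link (to rings E and G), while the para carbon is bare: the C2–C1(=O)–C6 pattern of cyclohexanone. The precursor is therefore an unsymmetrical (E,E)-2,6-bis(arylidene)cyclohexanone, made by two successive aldol condensations, with ring G as benzyl ether and ring E as free methyl salicylate. One rhodium-catalysed, redox-neutral isomerisation draws both exocyclic C=C bonds into the ring and delivers aromatic ring F, its OH and both CH2 links together. The ester carbon later becomes the CH2 joined to C6 of (S)-pinocembrin-derived ring A.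

Key step: step 3

Ring letters: A and C are the benzo and pyranone rings of the chromanone. B is the 2-phenyl ring and D the hydroxybenzyl ring on C8. E, F and G are the three phenol rings of the chain on C6, counted outwards.

Assumption: commercial natural pinocembrin is taken to be the (2S) enantiomer. Its enantiomeric purity is to be checked by chiral HPLC before use, and again on each flavanone after steps 6 and 7.

Design points:
- (a) A free ortho-OH on ring G would add to the ketone of the arylidene ketone and end in a xanthene, so ring G is masked. Benzyl is chosen because it leaves by neutral hydrogenolysis, so no boron or aluminium halide ever meets the ester or the diarylmethane links.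
- (b) The OH of ring E is para to the arylidene carbon and cannot reach the ketone. It stays free, which saves a deprotection.
- (c) Every alcoholic medium up to step 4 is methanol, so exchange at the methyl ester is degenerate.
- (d) Every operation on a flavanone is base-free. Base opens ring C to the chalcone, which would erode C2 and interchange C6 and C8.

Step 1
Reactants: 1 4-(cyclohex-1-en-1-yl)morpholine (morpholine enamine of cyclohexanone); 2 2-(benzyloxy)benzaldehyde
Product: 4 (2E)-2-[2-(benzyloxy)benzylidene]cyclohexan-1-one, via dienamine 3 (not isolated)
Conditions: 1 (1.1 equiv), toluene, reflux, Dean–Stark; then 1 M aq. HCl, rt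
Reagents that add atoms: water, O
Why: Stork-type enamine aldol condensation, in which the enamine carbon adds to the aldehyde, loss of water gives the cross-conjugated dienamine 3 whose twisted, hindered enamine unit resists a second condensation so that only one α-carbon is used, and mild acid hydrolysis releases the enone as the E isomer, which avoids the clash between aryl ring and carbonyl oxygen.

Step 2
Reactants: 4 (2E)-2-[2-(benzyloxy)benzylidene]cyclohexan-1-one; 5 methyl 5-formyl-2-hydroxybenzoate
Product: 6 methyl 5-{(E)-[(3E)-3-[2-(benzyloxy)benzylidene]-2-oxocyclohexylidene]methyl}-2-hydroxybenzoate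
Conditions: dry HCl (g), MeOH, 0 °C to rt
Reagents that add atoms: none
Why: Acid-catalysed Claisen–Schmidt condensation, in which the enol of 4 can form only towards the remaining α'-CH2 so the second aryl group is placed without ambiguity, acid instead of hydroxide spares the methyl ester and tolerates the free phenol, and reversible dehydration settles on the E,E isomer.

Step 3
Reactants: 6 methyl 5-{(E)-[(3E)-3-[2-(benzyloxy)benzylidene]-2-oxocyclohexylidene]methyl}-2-hydroxybenzoate
Product: 8 methyl 5-{3-[2-(benzyloxy)benzyl]-2-hydroxybenzyl}-2-hydroxybenzoate, via cyclohexa-2,5-dienone 7 (not isolated)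
Conditions: RhCl3·3H2O (10 mol %), MeOH–toluene, 90 °C, sealed tube, argon
Reagents that add atoms: none
Why: Methanol reduces trivalent rhodium chloride to a rhodium hydride, which adds to each enone in the conjugate sense (H to the exocyclic benzylic carbon, Rh to ring carbon C2 or C6) and leaves again by β-hydride elimination of a ring hydrogen at C3 or C5, so each C=C bond passes from the exocyclic to the endocyclic position. After both migrations the cross-conjugated dienone 7 is a non-aromatic tautomer of the phenol and enolises irreversibly by loss of a C4 hydrogen, which makes aromatisation the thermodynamic sink of the whole sequence. The closest known reaction type is the isoaromatisation of 2,6-dibenzylidenecyclohexanones to 2,6-dibenzylphenols by RhCl3·3H2O in hot alcohol, an exocyclic-to-endocyclic enone isomerisation. No ring is closed, because the six-membered carbocycle is already present and only becomes aromatic; no skeletal bond is formed and no stereocentre arises, the two E alkenes simply disappearing. The step needs complete double migration without net reduction and without damage to other groups: hydrogen-free conditions keep the hydride a shuttle, the only β-hydrogens that lead forward lie in the ring, and aryl benzyl ether, salicylate and phenol are inert. The ortho,ortho pattern of ring F is inherited from the α and α' carbons fixed in steps 1 and 2, and methanol is chosen because ethanol would exchange with the methyl ester.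

Step 4
Reactants: 8 methyl 5-{3-[2-(benzyloxy)benzyl]-2-hydroxybenzyl}-2-hydroxybenzoate
Product: 9 methyl 2-hydroxy-5-[2-hydroxy-3-(2-hydroxybenzyl)benzyl]benzoate
Conditions: H2 (1 atm), Pd/C (10 wt %), EtOAc–MeOH, rt
Reagents that add atoms: none
Why: Catalytic hydrogenolysis of an aryl benzyl ether, in which only the O–CH2Ph bond is activated while diarylmethane links, ester and phenols are inert at ambient pressure and temperature, so the OH of ring G is released under neutral conditions and before any labile benzylic alcohol exists.

Step 5
Reactants: 9 methyl 2-hydroxy-5-[2-hydroxy-3-(2-hydroxybenzyl)benzyl]benzoate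
Product: 10 4-[2-hydroxy-3-(2-hydroxybenzyl)benzyl]-2-(hydroxymethyl)phenol
Conditions: LiAlH4 (5 equiv), THF, 0 to 40 °C; cold dilute aq. KHSO4 to pH 5
Reagents that add atoms: none
Why: Ester reduction with LiAlH4, in which the three phenols are first deprotonated (hence the extra hydride), the salicylate ester is then reduced to the primary benzylic alcohol as methyl salicylate is reduced to saligenin, and a cold, weakly acidic quench avoids premature loss of water from the product.

Step 6
Reactants: 11 (2S)-pinocembrin [(2S)-5,7-dihydroxy-2-phenylchroman-4-one]; 12 2-hydroxybenzyl alcohol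
Product: 14 (2S)-5,7-dihydroxy-8-(2-hydroxybenzyl)-2-phenylchroman-4-one, via ortho-quinone methide 13 (not isolated)
Conditions: 11 (2 equiv), anhydrous ZnCl2, 1,4-dioxane, 70 °C, slow addition of 12; chromatography
Reagents that add atoms: none
Why: Lewis-acid-mediated Friedel–Crafts hydroxybenzylation through a zinc-bound ortho-quinone methide, in which ring A can add through C8 or C6, so excess recoverable 11 limits double alkylation, the C8 isomer 14 is separated from its C6 isomer by chromatography and is to be identified by the HMBC contact of the chelated 5-OH to a hydrogen-bearing C6, and the base-free medium together with the lack of a 4'-OH on ring B keeps ring C closed so that C2 stays S.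

Step 7
Reactants: 14 (2S)-5,7-dihydroxy-8-(2-hydroxybenzyl)-2-phenylchroman-4-one; 10 4-[2-hydroxy-3-(2-hydroxybenzyl)benzyl]-2-(hydroxymethyl)phenol
Product: 16 (2S)-5,7-dihydroxy-6-{2-hydroxy-5-[2-hydroxy-3-(2-hydroxybenzyl)benzyl]benzyl}-8-(2-hydroxybenzyl)-2-phenylchroman-4-one, via ortho-quinone methide 15 (not isolated)
Conditions: 14 (1.3 equiv), anhydrous ZnCl2, 1,4-dioxane, 70 °C, syringe-pump addition of 10
Reagents that add atoms: none
Why: The same Friedel–Crafts hydroxybenzylation, in which ionisation of the only benzylic alcohol (ortho to the OH of ring E) gives 15, this is captured by C6 as the single free carbon of the trioxygenated ring A and the most nucleophilic arene position present, slow addition keeps 15 dilute against self-condensation, and the base-free medium leaves the C2 stereocentre brought in with 11 untouched.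

Compound list
1 | 4-(cyclohex-1-en-1-yl)morpholine | C1CCC(=CC1)N1CCOCC1 | starting material
2 | 2-(benzyloxy)benzaldehyde | O=Cc1ccccc1OCc1ccccc1 | starting material
3 | 4-{(6E)-6-[2-(benzyloxy)benzylidene]cyclohex-1-en-1-yl}morpholine (not isolated) | C1(N2CCOCC2)=CCCC/C1=C\c1ccccc1OCc1ccccc1 | intermediate
4 | (2E)-2-[2-(benzyloxy)benzylidene]cyclohexan-1-one | O=C1CCCC/C1=C\c1ccccc1OCc1ccccc1 | intermediate
5 | methyl 5-formyl-2-hydroxybenzoate | COC(=O)c1cc(C=O)ccc1O | starting material
6 | methyl 5-{(E)-[(3E)-3-[2-(benzyloxy)benzylidene]-2-oxocyclohexylidene]methyl}-2-hydroxybenzoate | O=C1/C(=C/c2ccccc2OCc2ccccc2)CCC/C1=C\c1ccc(O)c(C(=O)OC)c1 | intermediate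
7 | methyl 5-({5-[2-(benzyloxy)benzyl]-6-oxocyclohexa-1,4-dien-1-yl}methyl)-2-hydroxybenzoate (not isolated) | O=C1C(Cc2ccccc2OCc2ccccc2)=CCC=C1Cc1ccc(O)c(C(=O)OC)c1 | intermediate
8 | methyl 5-{3-[2-(benzyloxy)benzyl]-2-hydroxybenzyl}-2-hydroxybenzoate | COC(=O)c1cc(Cc2cccc(Cc3ccccc3OCc3ccccc3)c2O)ccc1O | intermediate
9 | methyl 2-hydroxy-5-[2-hydroxy-3-(2-hydroxybenzyl)benzyl]benzoate | COC(=O)c1cc(Cc2cccc(Cc3ccccc3O)c2O)ccc1O | intermediate
10 | 4-[2-hydroxy-3-(2-hydroxybenzyl)benzyl]-2-(hydroxymethyl)phenol | OCc1cc(Cc2cccc(Cc3ccccc3O)c2O)ccc1O | intermediate
11 | (2S)-pinocembrin, (2S)-5,7-dihydroxy-2-phenylchroman-4-one | O=C1C[C@@H](c2ccccc2)Oc2cc(O)cc(O)c21 | starting material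
12 | 2-hydroxybenzyl alcohol | OCc1ccccc1O | starting material
13 | 6-methylidenecyclohexa-2,4-dien-1-one (not isolated) | C=C1C=CC=CC1=O | intermediate
14 | (2S)-5,7-dihydroxy-8-(2-hydroxybenzyl)-2-phenylchroman-4-one | O=C1C[C@@H](c2ccccc2)Oc2c(Cc3ccccc3O)c(O)cc(O)c21 | intermediate
15 | 4-[2-hydroxy-3-(2-hydroxybenzyl)benzyl]-6-methylidenecyclohexa-2,4-dien-1-one (not isolated) | C=C1C=C(Cc2cccc(Cc3ccccc3O)c2O)C=CC1=O | intermediate
16 | (2S)-5,7-dihydroxy-6-{2-hydroxy-5-[2-hydroxy-3-(2-hydroxybenzyl)benzyl]benzyl}-8-(2-hydroxybenzyl)-2-phenylchroman-4-one (CNP0107650.1) | O=C1C[C@@H](c2ccccc2)Oc2c(Cc3ccccc3O)c(O)c(Cc3cc(Cc4cccc(Cc5ccccc5O)c4O)ccc3O)c(O)c21 | target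

Total step count: 7. Longest linear sequence: 6 (steps 1 to 5, then step 7); step 6 is a one-step side branch.

Steps most likely to fail

Step 3.
- Risk: the isomerisation may stall after migration of only one double bond, or the alcohol may act as a net reductant and saturate an enone.
- Fallback: it sets out from 6 and comes back at 8, and it replaces the redox-neutral shift by a reduce-then-oxidise sequence. Both exocyclic alkenes are saturated with H2 over Pd/C poisoned with 2,2'-bipyridyl (EtOAc–MeOH, rt), a poison that suppresses cleavage of phenolic benzyl ethers. This gives methyl 5-({3-[2-(benzyloxy)benzyl]-2-oxocyclohexyl}methyl)-2-hydroxybenzoate F1 as a cis/trans mixture, both isomers of which converge. The saturated ketone is then aromatised by aerobic palladium-catalysed dehydrogenation (Pd(OCOCF3)2, 2-(dimethylamino)pyridine, TsOH, O2, DMSO, 80 °C) to phenol 8. The benzyl ether is kept on purpose, since a free ortho-OH next to the saturated ketone would cyclise.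

Step 7.
- Risk: self-condensation of the polyphenolic electrophile may outrun attack by the hindered C6. Long heating with the Lewis acid may also open ring C reversibly, which erodes C2 and interchanges C6 and C8.
- Fallback: it sets out from 10 and comes back at 16. The OH and the CH2OH of ring E are tied together with PhB(OH)2 (toluene, Dean–Stark) as the cyclic boronate 2-(2-hydroxybenzyl)-6-[(2-phenyl-4H-1,3,2-benzodioxaborinin-6-yl)methyl]phenol F2. This is a storable quinone methide precursor that does not self-condense on standing. BF3·OEt2 in CH2Cl2–dioxane at 0 °C to rt releases 15 gradually in the presence of 14, so the bond to C6 forms at a lower temperature. Aqueous work-up removes the boron.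

Step 6.
- Risk: poor positional selectivity between C8 and C6 of ring A, with double alkylation as a further drain. C6 lies between the two hydroxyls and may be favoured by the bond fixation that the 5-OH to C4=O chelate imposes.
- Fallback: it sets out from 11 and 10 and comes back at 16, and it inverts the order so that such a bias works for the route. Excess 11 is hydroxybenzylated with 10 (ZnCl2, dioxane, via 15) to give (2S)-5,7-dihydroxy-6-{2-hydroxy-5-[2-hydroxy-3-(2-hydroxybenzyl)benzyl]benzyl}-2-phenylchroman-4-one F3, which is purified by chromatography. The only remaining ring A carbon, C8, is then alkylated with an excess of cheap 12 (via 13) to reach 16.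

Further compounds
F1 | step 3 | methyl 5-({3-[2-(benzyloxy)benzyl]-2-oxocyclohexyl}methyl)-2-hydroxybenzoate (cis/trans mixture, both converge) | COC(=O)c1cc(CC2CCCC(Cc3ccccc3OCc3ccccc3)C2=O)ccc1O
F2 | step 7 | 2-(2-hydroxybenzyl)-6-[(2-phenyl-4H-1,3,2-benzodioxaborinin-6-yl)methyl]phenol | Oc1ccccc1Cc1cccc(Cc2ccc3OB(c4ccccc4)OCc3c2)c1O
F3 | step 6 | (2S)-5,7-dihydroxy-6-{2-hydroxy-5-[2-hydroxy-3-(2-hydroxybenzyl)benzyl]benzyl}-2-phenylchroman-4-one | O=C1C[C@@H](c2ccccc2)Oc2cc(O)c(Cc3cc(Cc4cccc(Cc5ccccc5O)c4O)ccc3O)c(O)c21
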